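Each ε-ring of this C2-symmetric carotenoid is read as a disguised isophorone (carotenoid numbering): C2–C3–C4–C5 with the C5 methyl is pent-3-en-2-one, and C6–C1 with the gem-dimethyl group and C7 is 3-methylbut-2-enal. An iminium-catalysed enantioselective [4+2] cycloaddition of the enone's 2-silyloxydiene with the enal forges C1–C2 and C5–C6 at once. Because C1 carries two identical methyls it is not stereogenic, so the catalyst has to set only C6; the transient C5 centre is erased when C4=C5 is installed. Trans-selective reduction then gives C3–OH, and the resulting C15 hydroxy aldehyde is used twice in a double Wittig reaction with a C10 bis-ylide, exploiting the symmetry about C15–C15'.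

Key step: step 2

Remark (numbering): in each ring C1 is the CMe2 carbon, C2 the CH2, C3 the carbinol carbon, C4 the ring CH=, C5 the methyl-bearing sp2 carbon and C6 the CH that bears the polyene (C7 onward).
Assumption: step 2 may give both epimers at C5 in 5, 6, 9 and 10; the cis isomers are drawn and named, and both epimers converge in step 4, where C5 becomes sp2.
Assumption: 1, 3, 7 (E isomer) and 15 are bought.

Step 1
Reactants: 1 (E)-pent-3-en-2-one
Product: 2 (E)-tert-butyldimethyl(penta-1,3-dien-2-yloxy)silane
Conditions: t-BuMe2SiOTf, Et3N, Et2O, 0 °C to rt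
Reagents that add atoms: tert-butyldimethylsilyl trifluoromethanesulfonate, CC(C)(C)[Si](C)(C)OS(=O)(=O)C(F)(F)F
Why: Soft enolisation of the enone at its α'-methyl group by the silyl triflate and amine (cross-conjugated silyl dienol ether formation) should give the 2-silyloxydiene with the E-propenyl unit untouched.

Step 2
Reactants: 3 3-methylbut-2-enal; 2 (E)-tert-butyldimethyl(penta-1,3-dien-2-yloxy)silane
Product: 6 (1S,2S)-2,6,6-trimethyl-4-oxocyclohexane-1-carbaldehyde, via iminium ion 4 (not isolated), via silyl enol ether aldehyde 5 (not isolated)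
Conditions: (2S,5S)-5-benzyl-2-tert-butyl-3-methylimidazolidin-4-one trifluoroacetate (20 mol %, second-generation imidazolidinone organocatalyst), 2 (2 equiv), MeCN/H2O 19:1, −20 to 0 °C; then 1 M HCl, THF, 0 °C
Reagents that add atoms: none
Why: Proposed new method: the amine salt condenses with 3 to the (E)-iminium ion 4, whose β-carbon (C1, carrying the two methyls) is attacked by the CH2 terminus (C2) of diene 2, the ring is closed at C5–C6 in the same catalyst-bound species, hydrolysis releases 5 and dilute acid cleaves its silyl enol ether to 6. The closest known reaction types are the imidazolidinone-catalysed Diels–Alder reaction of enals with dienes, iminium-catalysed Mukaiyama–Michael additions of silyl enol ethers and iminium activation of β,β-disubstituted enals toward hydride or nitromethane, whereas a β,β-disubstituted enal has not been shown as the two-carbon partner of such a cycloaddition. The six-membered ring is closed by an asynchronous [4+2] cycloaddition, which in its stepwise limit is a Mukaiyama–Michael addition followed by a 6-endo-trig enamine Michael closure onto the enone unit freed from 2. C1 is not stereogenic, so the only centre that matters is C6, and it is set by the catalyst: the 5-benzyl group shields one face of the s-trans (E)-iminium ion or of the derived (E)-enamine, and bond formation at C6 on the open face should give the 1S aldehyde, which is 6S in carotenoid numbering. The C5 centre needs no control because step 4 removes it, so endo/exo selectivity is irrelevant. The step needs regioselectivity and enough reactivity at a hindered β-carbon: the 2-silyloxy group and the C5 methyl of the diene both direct its CH2 terminus to the β-carbon of the enal, and the diene is used in excess to outrun self-condensation of the enal.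

Step 3
Reactants: 6 (1S,2S)-2,6,6-trimethyl-4-oxocyclohexane-1-carbaldehyde; 7 diethyl [(2E)-3-cyano-2-methylprop-2-en-1-yl]phosphonate
Product: 9 (2E,4E)-3-methyl-5-[(1R,2S)-2,6,6-trimethyl-4-oxocyclohexyl]penta-2,4-dienenitrile, via lithiated phosphonate 8 (not isolated)
Conditions: 7, n-BuLi, THF, −78 °C; then 6, −78 to −20 °C
Reagents that add atoms: none
Why: Horner–Wadsworth–Emmons olefination with the preformed lithium phosphonate should attack the aldehyde far faster than the hindered ring ketone and give the E-configured C7=C8 bond, while the low temperature and the absence of free base protect the α-stereocentre C6.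

Step 4
Reactants: 9 (2E,4E)-3-methyl-5-[(1R,2S)-2,6,6-trimethyl-4-oxocyclohexyl]penta-2,4-dienenitrile
Product: 11 (2E,4E)-3-methyl-5-[(1R)-2,6,6-trimethyl-4-oxocyclohex-2-en-1-yl]penta-2,4-dienenitrile, via trimethylsilyl enol ether 10 (not isolated)
Conditions: Me3SiOTf, Et3N, CH2Cl2, 0 °C; then Pd(OAc)2 (1.1 equiv), MeCN, rt
Reagents that add atoms: none
Why: Saegusa–Ito oxidation, in which enolisation away from the quaternary C1 gives the C3–C4 silyl enol ether and β-hydride elimination from the palladium enolate can only take the C5 hydrogen because C1 has none, so both C5 epimers should converge on the C4=C5 enone with C6 untouched.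

Step 5
Reactants: 11 (2E,4E)-3-methyl-5-[(1R)-2,6,6-trimethyl-4-oxocyclohex-2-en-1-yl]penta-2,4-dienenitrile
Product: 12 (2E,4E)-5-[(1R,4R)-4-hydroxy-2,6,6-trimethylcyclohex-2-en-1-yl]-3-methylpenta-2,4-dienenitrile
Conditions: lithium tri-sec-butylborohydride, THF, −78 °C
Reagents that add atoms: none
Why: 1,2-Reduction of the β-substituted enone by the bulky hydride should occur on the ring face away from the axial C1 methyl group, which lies opposite the pseudoaxial C6 side chain, so that the new C3 hydroxyl ends up trans to the chain (3R).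

Step 6
Reactants: 12 (2E,4E)-5-[(1R,4R)-4-hydroxy-2,6,6-trimethylcyclohex-2-en-1-yl]-3-methylpenta-2,4-dienenitrile
Product: 14 (2E,4E)-5-[(1R,4R)-4-hydroxy-2,6,6-trimethylcyclohex-2-en-1-yl]-3-methylpenta-2,4-dienal, via aluminium aldimine 13 (not isolated)
Conditions: i-Bu2AlH (3 equiv), CH2Cl2, −78 to −40 °C; then aqueous potassium sodium tartrate, wet silica gel, 0 °C
Reagents that add atoms: water, O
Why: Partial reduction of the nitrile by the aluminium hydride should stop at the N-aluminio aldimine, which is hydrolysed under nearly neutral conditions to the dienal without ionising the allylic C3 hydroxyl.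

Step 7
Reactants: 15 (2E,4E,6E)-2,7-dimethylocta-2,4,6-trienedial
Product: 16 (2E,4E,6E)-2,7-dimethylocta-2,4,6-triene-1,8-diol
Conditions: NaBH4, MeOH/THF, 0 °C
Reagents that add atoms: none
Why: Borohydride 1,2-reduction of both conjugated aldehyde groups should give the diol with the triene geometry unchanged.

Step 8
Reactants: 16 (2E,4E,6E)-2,7-dimethylocta-2,4,6-triene-1,8-diol
Product: 17 [(2E,4E,6E)-2,7-dimethylocta-2,4,6-triene-1,8-diyl]bis(triphenylphosphonium) dibromide
Conditions: Ph3P·HBr (2.1 equiv), MeOH, rt
Reagents that add atoms: triphenylphosphine hydrobromide, [Br-].[PH+](c1ccccc1)(c1ccccc1)c1ccccc1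
Why: Acid-promoted ionisation of the two allylic alcohols and capture of the allyl cations by triphenylphosphine at the primary termini (phosphonium salt formation from an allylic alcohol) should give the crystalline bis-salt.

Step 9
Reactants: 14 (2E,4E)-5-[(1R,4R)-4-hydroxy-2,6,6-trimethylcyclohex-2-en-1-yl]-3-methylpenta-2,4-dienal (2 equiv); 17 [(2E,4E,6E)-2,7-dimethylocta-2,4,6-triene-1,8-diyl]bis(triphenylphosphonium) dibromide
Product: 19 (3R,3'R,6R,6'R)-ε,ε-carotene-3,3'-diol, via bis-ylide 18 (not isolated)
Conditions: NaOMe, MeOH/CH2Cl2, 0 °C to rt; then heptane/EtOH, reflux (thermal Z to E isomerisation), crystallisation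
Reagents that add atoms: none
Why: A twofold Wittig reaction of the bis-ylide with two molecules of the same aldehyde should form both C11=C12 bonds, the free hydroxyls and the C6 centres being inert to methoxide at this temperature, and heating converts the 11Z isomers into the all-E polyene.

Compound list
1 | (E)-pent-3-en-2-one | C/C=C/C(C)=O | starting material
2 | (E)-tert-butyldimethyl(penta-1,3-dien-2-yloxy)silane | C/C=C/C(=C)O[Si](C)(C)C(C)(C)C | intermediate
3 | 3-methylbut-2-enal | CC(C)=CC=O | starting material
4 | (2R,5S)-5-benzyl-2-tert-butyl-3-methyl-1-(3-methylbut-2-en-1-ylidene)-4-oxoimidazolidin-1-ium trifluoroacetate, (E)-iminium ion of 3 | CC(C)=C/C=[N+]1/[C@H](C(C)(C)C)N(C)C(=O)[C@@H]1Cc2ccccc2.[O-]C(=O)C(F)(F)F | intermediate (not isolated)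
5 | (1S,2S)-4-[(tert-butyldimethylsilyl)oxy]-2,6,6-trimethylcyclohex-3-ene-1-carbaldehyde | C[C@H]1C=C(O[Si](C)(C)C(C)(C)C)CC(C)(C)[C@H]1C=O | intermediate (not isolated)
6 | (1S,2S)-2,6,6-trimethyl-4-oxocyclohexane-1-carbaldehyde | C[C@H]1CC(=O)CC(C)(C)[C@H]1C=O | intermediate
7 | diethyl [(2E)-3-cyano-2-methylprop-2-en-1-yl]phosphonate | CCOP(=O)(OCC)C/C(C)=C/C#N | starting material
8 | lithium salt of 7 (carbanion at the carbon next to phosphorus) | [Li+].CCOP(=O)(OCC)[CH-]/C(C)=C/C#N | intermediate (not isolated)
9 | (2E,4E)-3-methyl-5-[(1R,2S)-2,6,6-trimethyl-4-oxocyclohexyl]penta-2,4-dienenitrile | C[C@H]1CC(=O)CC(C)(C)[C@H]1/C=C/C(C)=C/C#N | intermediate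
10 | (2E,4E)-3-methyl-5-[(1S,2R)-2,6,6-trimethyl-4-(trimethylsilyloxy)cyclohex-3-en-1-yl]penta-2,4-dienenitrile | C[C@H]1C=C(O[Si](C)(C)C)CC(C)(C)[C@H]1/C=C/C(C)=C/C#N | intermediate (not isolated)
11 | (2E,4E)-3-methyl-5-[(1R)-2,6,6-trimethyl-4-oxocyclohex-2-en-1-yl]penta-2,4-dienenitrile | CC1=CC(=O)CC(C)(C)[C@H]1/C=C/C(C)=C/C#N | intermediate
12 | (2E,4E)-5-[(1R,4R)-4-hydroxy-2,6,6-trimethylcyclohex-2-en-1-yl]-3-methylpenta-2,4-dienenitrile | CC1=C[C@H](O)CC(C)(C)[C@H]1/C=C/C(C)=C/C#N | intermediate
13 | N-(diisobutylaluminio) aldimine of 14, as its O-diisobutylaluminium alkoxide | CC1=C[C@H](O[Al](CC(C)C)CC(C)C)CC(C)(C)[C@H]1/C=C/C(C)=C/C=N/[Al](CC(C)C)CC(C)C | intermediate (not isolated)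
14 | (2E,4E)-5-[(1R,4R)-4-hydroxy-2,6,6-trimethylcyclohex-2-en-1-yl]-3-methylpenta-2,4-dienal | CC1=C[C@H](O)CC(C)(C)[C@H]1/C=C/C(C)=C/C=O | intermediate
15 | (2E,4E,6E)-2,7-dimethylocta-2,4,6-trienedial | O=C/C(C)=C/C=C/C=C(C)/C=O | starting material
16 | (2E,4E,6E)-2,7-dimethylocta-2,4,6-triene-1,8-diol | OC/C(C)=C/C=C/C=C(C)/CO | intermediate
17 | [(2E,4E,6E)-2,7-dimethylocta-2,4,6-triene-1,8-diyl]bis(triphenylphosphonium) dibromide | c1ccccc1[P+](c1ccccc1)(c1ccccc1)C/C(C)=C/C=C/C=C(C)/C[P+](c1ccccc1)(c1ccccc1)c1ccccc1.[Br-].[Br-] | intermediate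
18 | [(2E,4E,6E)-2,7-dimethylocta-2,4,6-triene-1,8-diylidene]bis(triphenylphosphorane) | C(=P(c1ccccc1)(c1ccccc1)c1ccccc1)/C(C)=C/C=C/C=C(C)/C=P(c1ccccc1)(c1ccccc1)c1ccccc1 | intermediate (not isolated)
19 | (3R,3'R,6R,6'R)-ε,ε-carotene-3,3'-diol (lactucaxanthin) | CC1=C[C@H](O)CC(C)(C)[C@H]1/C=C/C(C)=C/C=C/C(C)=C/C=C/C=C(C)/C=C/C=C(C)/C=C/[C@H]1C(C)=C[C@H](O)CC1(C)C | target

Total step count: 9. Longest linear sequence: 7 steps (steps 1, 2, 3, 4, 5, 6 and 9, from 1).

Steps most likely to fail

1. Step 2 (Proposed new method). What may go wrong: slow conjugate addition to the β,β-disubstituted iminium ion, self-condensation of the enal through its dienamine, protodesilylation of the diene before it reacts, and erosion of the C6 configuration by enamine formation from the product. The fallback uses known chemistry, sets out from 2 and comes back at 6. (S)-4-Benzyloxazolidin-2-one is N-acylated with 3-methylbut-2-enoyl chloride (n-BuLi, THF, −78 °C) to the imide (S)-4-benzyl-3-(3-methylbut-2-enoyl)oxazolidin-2-one F1. An auxiliary-controlled Diels–Alder reaction of F1 with 2 (Et2AlCl, CH2Cl2, −78 to −30 °C) should add the diene to the chelated s-cis imide on the face away from the benzyl group, which is a far stronger two-carbon partner than the iminium ion, and give the adduct (4S)-4-benzyl-3-{(1S,2S)-4-[(tert-butyldimethylsilyl)oxy]-2,6,6-trimethylcyclohex-3-ene-1-carbonyl}oxazolidin-2-one F2. Reductive removal of the auxiliary (LiBH4, Et2O, 1 equiv H2O, 0 °C) gives [(1S,2R)-4-[(tert-butyldimethylsilyl)oxy]-2,6,6-trimethylcyclohex-3-en-1-yl]methanol F3. Oxidation with Dess–Martin periodinane (pyridine, CH2Cl2, 0 °C) gives aldehyde 5, and 1 M HCl in THF gives 6.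

2. Step 3. What may go wrong: enolisation of the hindered α-branched aldehyde by the phosphonate anion, which epimerises C6 and becomes loss of enantiopurity once C5 is flattened in step 4, together with sluggish addition to the neopentyl-type carbonyl. The fallback sets out from 6 and comes back at 9. 3-Methylbut-2-enenitrile is brominated at a methyl group (N-bromosuccinimide, dibenzoyl peroxide, PhCF3, reflux) to (2E)-4-bromo-3-methylbut-2-enenitrile F4, which triphenylphosphine in toluene converts to [(2E)-3-cyano-2-methylprop-2-en-1-yl]triphenylphosphonium bromide F5. Heating F5 with 6 in 1,2-epoxybutane lets the epoxide take up HBr and release the ylide [(2E)-3-cyano-2-methylprop-2-en-1-ylidene]triphenylphosphorane F6 without any added base, and the Wittig reaction should give 9 after isomerisation of any 7Z isomer with a trace of iodine.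

3. Step 5. What may go wrong: poor facial selectivity in the hydride addition (formation of the 3,6-cis alcohol) and competing conjugate reduction of the dienenitrile. The fallback sets out from 11 and comes back at 12. A Corey–Bakshi–Shibata reduction with (S)-1-methyl-3,3-diphenyltetrahydro-1H,3H-pyrrolo[1,2-c][1,3,2]oxazaborole (20 mol %) and catecholborane in toluene at −78 °C places the hydride under reagent control, with the C4=C5 alkene as the large group, and should give the 3R carbinol whatever the intrinsic bias of the ring. This fallback makes no new compound (F0).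

Further compounds
F1 | step 2 | (S)-4-benzyl-3-(3-methylbut-2-enoyl)oxazolidin-2-one | CC(C)=CC(=O)N1[C@@H](Cc2ccccc2)COC1=O
F2 | step 2 | (4S)-4-benzyl-3-{(1S,2S)-4-[(tert-butyldimethylsilyl)oxy]-2,6,6-trimethylcyclohex-3-ene-1-carbonyl}oxazolidin-2-one | C[C@H]1C=C(O[Si](C)(C)C(C)(C)C)CC(C)(C)[C@H]1C(=O)N2[C@@H](Cc3ccccc3)COC2=O
F3 | step 2 | [(1S,2R)-4-[(tert-butyldimethylsilyl)oxy]-2,6,6-trimethylcyclohex-3-en-1-yl]methanol | C[C@H]1C=C(O[Si](C)(C)C(C)(C)C)CC(C)(C)[C@H]1CO
F4 | step 3 | (2E)-4-bromo-3-methylbut-2-enenitrile | N#C/C=C(\C)CBr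
F5 | step 3 | [(2E)-3-cyano-2-methylprop-2-en-1-yl]triphenylphosphonium bromide | N#C/C=C(\C)C[P+](c1ccccc1)(c1ccccc1)c1ccccc1.[Br-]
F6 | step 3 | [(2E)-3-cyano-2-methylprop-2-en-1-ylidene]triphenylphosphorane | N#C/C=C(\C)C=P(c1ccccc1)(c1ccccc1)c1ccccc1
F0 | step 5 | none | none
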